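Take the target and side product made in each interval and compare them.

| setting | cedar | maple | oak | summer | dawn | winter |
|---|---|---|---|---|---|---|
| substrate | 0.065 M | 0.065 M | 0.065 M | 0.065 M | 0.065 M | 0.065 M (fed, over 80.0 min) |
| free catalyst | 3.2 mM | 3.2 mM | 3.2 mM | 3.2 mM | 3.2 mM | 3.2 mM |
| added ligand | 2.5 mM | 1.7 mM | 3.8 mM | 2.5 mM | 2.5 mM | 2.5 mM |
| remark | run made earlier | run made earlier | run made earlier | everything together in a closed stirred flask, run for 80 min | one stirred flow tank at steady state, fed with the mixture as stated, mean residence time 80 min | a stirred flask in which substrate is dosed at a steady rate over 80.0 min without added volume, worked up at 80 min |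
| time |  |  |  | 80 min |  | 80 min |



| run | time / min | target / % | side product / % | substrate / % |
|---|---|---|---|---|
| cedar | 4.00 | 50.3 | 12.5 | 36.3 |
| cedar | 6.00 | 60.2 | 18.5 | 20.4 |
| cedar | 8.00 | 65.9 | 22.0 | 11.2 |
| cedar | 15.0 | 71.3 | 26.9 | 1.6 |
| cedar | 20.0 | 71.9 | 28.8 | 1.3 |
| cedar | 30.0 | 71.1 | 27.9 | 0.2 |
| cedar | 50.0 | 71.5 | 28.0 | 0.1 |
| maple | 12.0 | 71.9 | 24.5 | 3.3 |
| maple | 25.0 | 74.4 | 25.2 | 0.2 |
| maple | 30.0 | 74.2 | 25.9 | 0.4 |
| maple | 50.0 | 74.4 | 26.2 | 0.5 |
| maple | 60.0 | 74.5 | 26.1 | 0 |
| maple | 80.0 | 73.8 | 26.1 | 0.9 |
| oak | 6.00 | 55.6 | 17.9 | 24.6 |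
| oak | 10.0 | 63.4 | 25.6 | 9.8 |
| oak | 15.0 | 65.1 | 31.4 | 3.5 |
| oak | 25.0 | 66.6 | 32.9 | 0 |
| oak | 30.0 | 65.8 | 33.5 | 0 |
| oak | 50.0 | 65.3 | 34.4 | 0 |
| oak | 80.0 | 66.5 | 34.1 | 0 |

(readings scatter by 0.5 percentage points)



- percent here means substrate units held: one side product counts as two
- the stated concentrations are those of everything mixed, before any reaction; amounts are the same in each set-up
- what was read earlier has a scatter of 0.5 percentage points, one standard deviation
- the feed brings no volume worth counting
- the earlier runs were made in a closed, stirred flask
- a reading or a percentage of target counts all its forms, free or not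



- order of the set-ups by the share of target in all that became target or side product, at the outlet or at the end, highest first (summer / dawn / winter)
- share of target in all that became target or side product, at the outlet or at the end, summer
- share of target in all that became target or side product, at the outlet or at the end, dawn
- share of target in all that became target or side product, at the outlet or at the end, winter



I wrote P for target and O for side product, both in percent of the substrate charged. In cedar the ratio of new O to new P rose as P grew, so I tried dO/dP = P/T. Here T is the crossover target, the level of target at which both grow equally. Over a closed run this gives T = P·P/(2·O), and the cedar plateau gives 91.3 %. Summer repeats cedar's recipe, so I took its share (selectivity) as 71.9 %.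

But T isn't constant. Between 8.00 min and 15.0 min cedar gave 75.6 %, a reading with wide scatter. The plateau value also fell with ligand, from 106 % in maple to 64.8 % in oak. Oak held more ligand than catalyst, yet its substrate was down to 3.5 % at 15.0 min. So I read the ligand as taking catalyst gradually, with T sinking as it does.

Dawn sits at its outlet P, so O/P = P/T. With the late T and the charge fully converted, dawn gives 57.0 %. Taking winter by the closed-run rule, with the same T, I got 68.7 %. But T was probably still sinking, and by cedar's 15.0 min winter has received 18.8 % of its feed. So I expected both flasks to come out lower than these estimates.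

The forecast gave summer > winter > dawn, with 71.8 %, 59 % and 69 %, noting that “the tank always sits at high target”.

The flasks gave summer > winter > dawn, with 71.7 %, 52.2 % and 58.8 %.

    free catalyst + added ligand ⇌ idle complex A (K = 35000 M⁻¹, k = 65.0 M⁻¹ min⁻¹)
    substrate + free catalyst ⇌ catalyst intermediate (K = 38.0 M⁻¹, k = 550 M⁻¹ min⁻¹)
    catalyst intermediate → free catalyst + target (k = 6.50 min⁻¹)
    substrate + target → side product (k = 1.50 M⁻¹ min⁻¹)
    free catalyst + target ⇌ idle complex B (K = 8.00 M⁻¹, k = 4.30 M⁻¹ min⁻¹)

Winter at 80.0 min held 53.9 % target and 37.7 % side product, so its T was 38.5 %, lower than cedar's. A neighbouring flask repeated summer with 0.013 M of free catalyst. Scaling T with that charge gave 371 % and a share of 89.3 %. That flask gave 93.4 %, with 6.60 % side product.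

The readings are simulated with made-up constants, and the scatter is random.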